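## Analysis of the target

Target 30 is a flavone. Ring A (C4a, C5, C6, C7, C8, C8a) is fused to the pyranone ring C (O1, C2, C3, C4), and C2 carries the 4‑hydroxyphenyl ring B. C8 bears a CH(Ph)CH2CO2H chain whose methine carbon is the only stereocentre, (R)-configured, so only its absolute sense and its survival have to be controlled. Ring A is pentasubstituted: oxygen on C5, C7 and C8a, carbon on C4a and C8, hydrogen only on C6. The sensitive points are the carboxyl group next to the C7 hydroxyl (closure to a six-membered aryl lactone under acid), ring C (hot protic acid can open it and reclose it through the C5 oxygen, which would move the chain to C6), and three oxidisable phenols. The difficulty is to place a stereodefined diaryl methine on the most hindered carbon of a phloroglucinol ring and to decide which ring oxygen becomes O1. The strategy reads ring A as a 2‑alkylresorcinol with a third oxygen para to the chain: C8 lies between C7–O and C8a–O, and C5–O is para to C8. A siloxyalkyne and a methoxy-substituted vinylketene assemble exactly this pattern: the ketene oxygen becomes the free C8a hydroxyl (future O1), the siloxy group sits on C7 and the methoxy group on C5. The two oxygens flanking C8 give the same 8‑substituted flavone whichever closes ring C; the para oxygen must stay capped, and it does.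

## Retrosynthetic reasoning

**30 back to 28 and 27.** Only protecting groups are removed at the end: two methyl ethers (C5, C4') and the tert‑butyl ester in 28, and before that the silyl ether of 27. A boron Lewis acid at low temperature is planned instead of hot protic acid, because the latter invites the C8 to C6 migration through ring C. Lactone 29 is accepted as a transient form and reopened by hydroxide, so the last operation is basic and delivers the open hydroxy acid.

**27 back to 25 (O1–C2).** Ring C is opened at O1–C2, giving ynone 25 with a free C8a hydroxyl. The forward step must close six-membered and not five-membered; routing it through amino enone 26 secures that. Only the C8a oxygen is free and the C5 oxygen is methylated, so closure can give only the 8‑substituted flavone.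

**25 back to 24, then 22 and 23 (C3–C4).** The ynone comes from propargylic alcohol 24, and this from aldehyde 22 and the acetylide of 23. Ring B, C2 and C3 thus arrive as one commercial piece, and the carbonyl carbon C4 is already on the ring.

**22 back to 21 (C4–C4a).** The formyl carbon is removed from the position ortho to the only free phenol. In 21 that phenol has a single free ortho carbon, so a chelation-controlled ortho-formylation has one possible outcome.

**21 back to 12 and 16 (C8a–C8, C6–C7, C4a–C8a).** Ring A is taken apart into siloxyalkyne 12 and diazo ketone 16, the precursor of vinylketene 17. Cutting here puts the stereocentre on an open-chain alkyne, where it is easy to make. All three ring oxygens arrive differentiated (free, silylated, methylated), and the chain is placed on the most hindered ring carbon by construction rather than by substitution on a preformed trioxygenated ring. The forward reaction must join ketene and alkyne in one orientation and leave the propargylic methine untouched.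

**12 back to 9 and 8 (C–O at the alkyne terminus, ester alkyl).** The siloxy group is traced to the terminal alkyne of 9 by acetylide oxidation and O‑silylation. The tert‑butyl ester of 9 is chosen because it resists phenoxide and acetylide in later steps and falls with Lewis acid at the end. It comes from acid 8.

**8 back to 5, then 3 and 4, then 1 and 2 (the stereocentre).** The bond between the methine and the alkyne is cut. The forward reaction is a catalytic asymmetric conjugate alkynylation of benzylidene compound 3 with silylalkyne 4. Loss of the extra carboxyl and of the silyl group from adduct 5 gives 8. The descriptor changes along the way (R in 5, S in 8 and 9, R again from 11 and 12 on) only because silicon or oxygen on the alkyne terminus raises the alkynyl group above phenyl in the priority order; the geometry is never altered. 3 is the condensation product of 1 and 2.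

**16 back to 14 and 13.** The diazo group is introduced by diazo transfer onto the methyl group of enone 14, which avoids diazomethane on an acryloyl system. 14 comes from ketal 13 by loss of one methoxy group as the alcohol.

## Alternatives that were turned down

**Alternative 1:** Ring A is cut at C8–C8a and C4a–C5. Rings B and C stay intact in sulfinyl pyranone A1, and C5 to C8 with the stereocentre are placed in silyloxydiene A2. Forward, a (4+2) cycloaddition across the C5=C6 bond of A1 (future C4a=C8a), followed by loss of the sulfur group, the methoxy group and the silyl groups, would give flavone A3.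
- For it: A3 is two protecting groups away from 30, ring C never has to be built on a hindered phenol, and the polarity of A2 fixes which terminus meets the oxygen-bearing carbon.
- Against it: the ring double bond of a 4‑pyranone is part of a vinylogous ester and is a reluctant dienophile even when sulfinylated. The diene terminus that must bond to it carries the branched CH(Ph) group. The stereocentre of A2 is allylic to the diene, where a 1,5‑hydrogen shift at the temperatures a slow cycloaddition needs would erase it. A2 also requires double enol silylation of a keto ester beside a second ester.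
- Comparison: alternative 1 is clearly stronger in step economy after the key step (two deprotections against six steps). The chosen route offers instead a first bond formation between a small, strongly electrophilic ketene and a polarity-matched alkyne, followed only by unimolecular pericyclic steps, with the stereocentre propargylic and never next to a diene.

**Alternative 2:** Ring C is cut at O1–C8a, C4–C4a and O1–C2. A finished ring A enters as aryne precursor A4, and C2, C3, C4 with ring B enter as acid A5. Forward, CsF would release the C4a–C8a aryne; the carboxylate of A5 adds through oxygen at C8a, the aryl anion at C4a takes the acyl carbon, and the phenoxide closes onto the ynone to give A6.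
- For it: three bonds and ring C in one operation from two stable pieces. On this point it is stronger than the chosen route, which needs four steps for the same ring.
- Against it: the oxygen must add to C8a, the aryne carbon flanked by the branched C8 substituent. The C5 methoxy group directs in the right sense but sterics oppose it, and the wrong sense gives a constitutional isomer. The final phenoxide can also close five-membered. A4 is a hexasubstituted benzene with the stereocentre between two ortho substituents; making it is the real problem and is left open. The unchelated C7 methyl ether of A6 needs forcing cleavage, with the ring C migration risk.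
- Comparison: the chosen route builds ring A and installs the C8 chain in one event and delivers the three oxygens already differentiated.

**Alternative 3:** The phenyl group on the stereocentre is cut at two ring bonds and built from terminal alkyne A7 and diene A8. Forward, CoBr2(dppe), reduced in the flask by zinc metal with ZnI2, joins them to a 1,4‑cyclohexadiene that DDQ aromatises in the same flask to A9.
- For it: neutral, catalytic, tolerant of ester and ethers, no regiochemical question with a symmetrical diene, and the stereocentre is not touched. As a reaction it is probably more dependable than the benzannulation, and on that point it is stronger.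
- Against it: it spends the ring-forming step on the one ring that needs none, since a plain phenyl group is available in aldehyde 1. A7 still requires a stereocentre set next to a doubly ortho-substituted trioxygenated aryl group. Everything hard about 30 (ring A, the choice of O1, ring C) remains after A9, with as many later steps as in the chosen route.
- Comparison: the chosen strategy gives its ring-forming step to ring A, where the substitution pattern is the problem.

Key step: step 8

Assumption 1: the sense of induction in step 2 is not predicted here; the antipode of the bisphosphine that furnishes (R)-5 is used (both are available), and the assignment is checked by correlation at acid 8.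
Assumption 2: after the BBr3 stage of step 14 the material is treated as lactone 29; any open acid present is carried through the hydroxide stage unchanged.

## Route

Step 1
Reactants: 1 benzaldehyde; 2 2,2-dimethyl-1,3-dioxane-4,6-dione (Meldrum's acid)
Product: 3 5-benzylidene-2,2-dimethyl-1,3-dioxane-4,6-dione
Conditions: pyrrolidine/AcOH (10 mol %), toluene, rt
Reagents that add atoms: none
Why: Knoevenagel condensation of a non-enolisable aldehyde with a strongly acidic methylene compound; the acceptor is symmetrical, so no alkene geometry arises.

Step 2
Reactants: 3 5-benzylidene-2,2-dimethyl-1,3-dioxane-4,6-dione; 4 ethynyltrimethylsilane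
Product: 5 2,2-dimethyl-5-[(1R)-1-phenyl-3-(trimethylsilyl)prop-2-yn-1-yl]-1,3-dioxane-4,6-dione
Conditions: [Rh(OAc)(C2H4)2]2 (2.5 mol %), 3,5-Xyl-MeO-BIPHEP (5.5 mol %, one antipode), 4 (3 equiv), 1,4-dioxane/H2O 10:1, 15 °C
Reagents that add atoms: none
Why: Rhodium-catalysed asymmetric conjugate alkynylation: an alkynyl complex of monovalent rhodium formed from 4 adds across the doubly activated alkene of 3 and the rhodium enolate is protonated, the silyl group suppressing alkyne dimerisation. The new stereocentre is set by the chiral bisphosphine on rhodium, which selects one face of the benzylidene carbon (catalyst control).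

Step 3
Reactants: 5 2,2-dimethyl-5-[(1R)-1-phenyl-3-(trimethylsilyl)prop-2-yn-1-yl]-1,3-dioxane-4,6-dione
Product: 8 (S)-3-phenylpent-4-ynoic acid, via malonic acid 6 (not isolated), via silylated acid 7 (not isolated)
Conditions: DMF/H2O 10:1, 100 °C; then K2CO3 (3 equiv), MeOH, rt; 1 M HCl work-up
Reagents that add atoms: water, O
Why: Hydrolytic opening of the dioxanedione and decarboxylation of malonic acid 6, then methoxide-mediated cleavage of the alkynyl C–Si bond. The methine is β to the carboxyl and is not touched; its descriptor changes to S only because ethynyl ranks below phenyl.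

Step 4
Reactants: 8 (S)-3-phenylpent-4-ynoic acid
Product: 9 tert-butyl (S)-3-phenylpent-4-ynoate
Conditions: Cl3CC(=NH)Ot-Bu (2.5 equiv), CH2Cl2/cyclohexane, rt
Reagents that add atoms: tert-butyl 2,2,2-trichloroacetimidate, CC(C)(C)OC(=N)C(Cl)(Cl)Cl
Why: Imidate tert-butylation: the acid protonates the imidate and the carboxylate captures the tert-butyl cation; no base is present, so the alkyne and the propargylic methine are left alone.

Step 5
Reactants: 9 tert-butyl (S)-3-phenylpent-4-ynoate
Product: 12 tert-butyl (R)-3-phenyl-5-(triisopropylsilyloxy)pent-4-ynoate, via lithium acetylide 10 (not isolated), via lithium ynolate 11 (not isolated)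
Conditions: n-BuLi (1.0 equiv), THF, −78 °C; LiOOt-Bu (1.1 equiv, from t-BuOOH and LiN(SiMe3)2, THF, −78 °C), −78 → −10 °C; TIPSOTf (1.2 equiv), −78 → 0 °C
Reagents that add atoms: tert-butyl hydroperoxide (as its lithium salt), CC(C)(C)OO; triisopropylsilyl trifluoromethanesulfonate, CC(C)[Si](OS(=O)(=O)C(F)(F)F)(C(C)C)C(C)C
Why: Kinetic deprotonation of the sp C–H by one equivalent of n-BuLi at −78 °C is faster than attack on or enolisation of the hindered ester; electrophilic oxygen transfer from the lithium peroxide gives ynolate 11, and O‑silylation with the bulky triflate gives the siloxyalkyne. This acetylide oxidation and silylation sequence is the standard access to triisopropylsiloxyalkynes; the configuration is unchanged (descriptor R again for priority reasons).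

Step 6
Reactants: 13 3,3-dimethoxybutan-2-one
Product: 14 3-methoxybut-3-en-2-one
Conditions: p-TsOH·H2O (1 mol %), hydroquinone (trace), neat, 150 °C, MeOH distilled off; then distillation under reduced pressure
Reagents that add atoms: none
Why: Acid-catalysed elimination of methanol from the ketal through the oxocarbenium ion, driven by removal of methanol; the only β-hydrogens are on the C4 methyl group, so one enol ether can form.

Step 7
Reactants: 14 3-methoxybut-3-en-2-one
Product: 16 1-diazo-3-methoxybut-3-en-2-one, via trifluoroacetyl ketone 15 (not isolated)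
Conditions: LiN(SiMe3)2, THF, −78 °C; CF3CO2CH2CF3; dilute HCl work-up; crude 15, MsN3, Et3N, H2O (1 equiv), MeCN, rt
Reagents that add atoms: methanesulfonyl azide, CS(=O)(=O)N=[N+]=[N-]
Why: Detrifluoroacetylative diazo transfer: Claisen-type trifluoroacetylation of the only possible enolate activates the methyl carbon for diazo transfer from the sulfonyl azide, and the trifluoroacetyl group leaves as the N‑sulfonyl amide. Diazomethane, which would add to the enone, is avoided.

Step 8
Reactants: 12 tert-butyl (R)-3-phenyl-5-(triisopropylsilyloxy)pent-4-ynoate; 16 1-diazo-3-methoxybut-3-en-2-one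
Product: 21 tert-butyl (R)-3-[2-hydroxy-4-methoxy-6-(triisopropylsilyloxy)phenyl]-3-phenylpropanoate, via vinylketene 17 (not isolated), via cyclobutenone 18 (not isolated), via dienylketene 19 (not isolated), via cyclohexadienone 20 (not isolated)
Conditions: 12 (1.0 equiv), 16 (2 equiv, two portions), degassed ClCH2CH2Cl (0.15 M), hν 254 nm (low-pressure Hg lamps, quartz), rt; then 80 °C
Reagents that add atoms: none
Why: Irradiation expels dinitrogen from 16 and the 1‑methoxyvinyl group migrates (photochemical Wolff rearrangement) to give vinylketene 17. Its electrophilic carbonyl carbon is attacked by the nucleophilic, chain-bearing carbon of the polarised siloxyalkyne 12 and the ketene α-carbon bonds to the siloxy carbon, a (2+2) cycloaddition that gives cyclobutenone 18 and forms C8a–C8 and C6–C7 of the target. Reversible four-electron electrocyclic opening of 18 (light or heat) gives dienylketene 19, and ring A is closed by thermal disrotatory six-electron electrocyclisation of the ketene carbon onto the terminal methylene (C4a–C8a), after which dienone 20 tautomerises to the phenol. The closest known reaction type is the Danheiser benzannulation in its photochemical Wolff form with triisopropylsiloxyalkynes, which delivers monosilylated 2‑alkylresorcinols of this 5‑methoxy pattern. No stereocentre is formed in the product: the ring carbon of 18 that carries the methoxyvinyl group is stereogenic only transiently, and the side-chain methine is a spectator with no acidic or migrating hydrogen under these neutral conditions. The step needs regioselectivity in the cycloaddition, secured by the oxygen-induced polarity of the alkyne against the ketene, and capture of 17 by the alkyne in preference to self-reaction, for which 16 is used in excess and added in portions. The triisopropylsilyl group keeps the siloxyalkyne from rearranging to a silylketene at 80 °C, and the tert-butyl ester is too hindered to acylate the new phenol.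

Step 9
Reactants: 21 tert-butyl (R)-3-[2-hydroxy-4-methoxy-6-(triisopropylsilyloxy)phenyl]-3-phenylpropanoate
Product: 22 tert-butyl (R)-3-[3-formyl-2-hydroxy-4-methoxy-6-(triisopropylsilyloxy)phenyl]-3-phenylpropanoate
Conditions: MgCl2 (anhydrous, 2 equiv), Et3N (4 equiv), (CH2O)n (6 equiv), MeCN, 75 °C; cold 1 M HCl work-up
Reagents that add atoms: paraformaldehyde (as formaldehyde), C=O
Why: Magnesium-mediated ortho-formylation (Casnati–Skattebøl type): the magnesium phenoxide delivers formaldehyde to the ortho carbon through a chelate, and the benzylic alkoxide is oxidised by hydride transfer to a second formaldehyde. The only free ortho carbon is the future C4a and the chelate does not reach the para position; without strong acid the silyl ether and the ester persist.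

Step 10
Reactants: 22 tert-butyl (R)-3-[3-formyl-2-hydroxy-4-methoxy-6-(triisopropylsilyloxy)phenyl]-3-phenylpropanoate; 23 4-ethynylanisole
Product: 24 tert-butyl (3R)-3-[2-hydroxy-3-[1-hydroxy-3-(4-methoxyphenyl)prop-2-yn-1-yl]-4-methoxy-6-(triisopropylsilyloxy)phenyl]-3-phenylpropanoate (both epimers at the carbinol carbon)
Conditions: 23 (3.0 equiv), n-BuLi (2.9 equiv), THF, −78 °C; then 22, −78 → 0 °C; sat. NH4Cl
Reagents that add atoms: none
Why: 1,2‑Addition of a lithium acetylide to an aldehyde: the first equivalent forms the lithium phenoxide and the second adds to the formyl group. The tert-butyl ester and the aryl silyl ether are inert to acetylides at this temperature; the carbinol centre forms without control and is removed in the next step.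

Step 11
Reactants: 24 tert-butyl (3R)-3-[2-hydroxy-3-[1-hydroxy-3-(4-methoxyphenyl)prop-2-yn-1-yl]-4-methoxy-6-(triisopropylsilyloxy)phenyl]-3-phenylpropanoate
Product: 25 tert-butyl (R)-3-[2-hydroxy-4-methoxy-3-[3-(4-methoxyphenyl)prop-2-ynoyl]-6-(triisopropylsilyloxy)phenyl]-3-phenylpropanoate
Conditions: MnO2 (activated, excess), CH2Cl2, rt
Reagents that add atoms: none
Why: MnO2 oxidises the benzylic and propargylic alcohol selectively under neutral conditions; the ynone is stabilised by a hydrogen bond from the ortho phenol.

Step 12
Reactants: 25 tert-butyl (R)-3-[2-hydroxy-4-methoxy-3-[3-(4-methoxyphenyl)prop-2-ynoyl]-6-(triisopropylsilyloxy)phenyl]-3-phenylpropanoate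
Product: 27 tert-butyl (R)-3-[5-methoxy-2-(4-methoxyphenyl)-4-oxo-7-(triisopropylsilyloxy)-4H-chromen-8-yl]-3-phenylpropanoate, via amino enone 26 (not isolated)
Conditions: Et2NH (5 equiv), EtOH, rt → 60 °C
Reagents that add atoms: none
Why: Amine-mediated 6‑endo cyclisation: Et2NH adds to the ynone to give amino enone 26, and the C8a hydroxyl then replaces the amine at the β-carbon by addition and elimination, which can only give the six-membered pyranone, so five-membered closure is excluded. Should the silyl ether be partly lost here, the material converges in step 13.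

Step 13
Reactants: 27 tert-butyl (R)-3-[5-methoxy-2-(4-methoxyphenyl)-4-oxo-7-(triisopropylsilyloxy)-4H-chromen-8-yl]-3-phenylpropanoate
Product: 28 tert-butyl (R)-3-[7-hydroxy-5-methoxy-2-(4-methoxyphenyl)-4-oxo-4H-chromen-8-yl]-3-phenylpropanoate
Conditions: n-Bu4NF (1.1 equiv), AcOH (1.1 equiv), THF, 0 °C
Reagents that add atoms: none
Why: Fluoride cleaves the aryl silyl ether through Si–F bond formation; acetic acid buffers the acidic C7 phenoxide, and the methyl ethers and the ester are untouched.

Step 14
Reactants: 28 tert-butyl (R)-3-[7-hydroxy-5-methoxy-2-(4-methoxyphenyl)-4-oxo-4H-chromen-8-yl]-3-phenylpropanoate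
Product: 30 (R)-3-[5,7-dihydroxy-2-(4-hydroxyphenyl)-4-oxo-4H-chromen-8-yl]-3-phenylpropanoic acid, via lactone 29 (not isolated)
Conditions: BBr3 (8 equiv), CH2Cl2, −78 °C → rt; ice-water; then 1 M LiOH, THF, 0 °C → rt, under argon; 1 M HCl to pH 3 at 0 °C
Reagents that add atoms: lithium hydroxide, [Li+].[OH-]
Why: BBr3 cleaves both aryl methyl ethers (the C5 ether fastest, helped by chelation to the C4 carbonyl) and the tert-butyl ester by bromide attack on the boron-activated groups; the boron-bound carboxyl and C7 oxygen should close to lactone 29, which aqueous LiOH reopens, and cold acidification gives the open hydroxy acid. Low temperature and the absence of hot protic acid avoid opening of ring C, and the diaryl methine has no pathway for epimerisation.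

## Compound list

1 | benzaldehyde | O=Cc1ccccc1 | starting material
2 | 2,2-dimethyl-1,3-dioxane-4,6-dione | CC1(C)OC(=O)CC(=O)O1 | starting material
3 | 5-benzylidene-2,2-dimethyl-1,3-dioxane-4,6-dione | CC1(C)OC(=O)C(=Cc2ccccc2)C(=O)O1 | intermediate
4 | ethynyltrimethylsilane | C#C[Si](C)(C)C | starting material
5 | 2,2-dimethyl-5-[(1R)-1-phenyl-3-(trimethylsilyl)prop-2-yn-1-yl]-1,3-dioxane-4,6-dione | CC1(C)OC(=O)C([C@H](c2ccccc2)C#C[Si](C)(C)C)C(=O)O1 | intermediate
6 | 2-[(1R)-1-phenyl-3-(trimethylsilyl)prop-2-yn-1-yl]propanedioic acid (not isolated) | OC(=O)C(C(=O)O)[C@H](c1ccccc1)C#C[Si](C)(C)C | intermediate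
7 | (R)-3-phenyl-5-(trimethylsilyl)pent-4-ynoic acid (not isolated) | OC(=O)C[C@H](c1ccccc1)C#C[Si](C)(C)C | intermediate
8 | (S)-3-phenylpent-4-ynoic acid | OC(=O)C[C@H](c1ccccc1)C#C | intermediate
9 | tert-butyl (S)-3-phenylpent-4-ynoate | CC(C)(C)OC(=O)C[C@H](c1ccccc1)C#C | intermediate
10 | lithium acetylide of 9, tert-butyl 5-lithio-3-phenylpent-4-ynoate with C3 as in 9 (not isolated) | CC(C)(C)OC(=O)C[C@H](c1ccccc1)C#C[Li] | intermediate
11 | lithium (3R)-5-(tert-butoxy)-5-oxo-3-phenylpent-1-yn-1-olate (not isolated) | CC(C)(C)OC(=O)C[C@H](c1ccccc1)C#CO[Li] | intermediate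
12 | tert-butyl (R)-3-phenyl-5-(triisopropylsilyloxy)pent-4-ynoate | CC(C)(C)OC(=O)C[C@H](c1ccccc1)C#CO[Si](C(C)C)(C(C)C)C(C)C | intermediate
13 | 3,3-dimethoxybutan-2-one | CC(=O)C(C)(OC)OC | starting material
14 | 3-methoxybut-3-en-2-one | C=C(OC)C(C)=O | intermediate
15 | 1,1,1-trifluoro-5-methoxyhex-5-ene-2,4-dione (not isolated) | C=C(OC)C(=O)CC(=O)C(F)(F)F | intermediate
16 | 1-diazo-3-methoxybut-3-en-2-one | C=C(OC)C(=O)C=[N+]=[N-] | intermediate
17 | 3-methoxybuta-1,3-dien-1-one, the vinylketene (not isolated) | C=C(OC)C=C=O | intermediate
18 | tert-butyl (3R)-3-[3-(1-methoxyethenyl)-4-oxo-2-(triisopropylsilyloxy)cyclobut-1-en-1-yl]-3-phenylpropanoate, both epimers at the ring methine (not isolated) | CC(C)(C)OC(=O)C[C@H](c1ccccc1)C1=C(O[Si](C(C)C)(C(C)C)C(C)C)C(C(=C)OC)C1=O | intermediate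
19 | tert-butyl (3R,5E)-7-methoxy-4-(oxomethylidene)-3-phenyl-5-(triisopropylsilyloxy)octa-5,7-dienoate, the dienylketene (not isolated) | CC(C)(C)OC(=O)C[C@H](c1ccccc1)C(=C=O)/C(O[Si](C(C)C)(C(C)C)C(C)C)=C\C(=C)OC | intermediate
20 | tert-butyl (3R)-3-[4-methoxy-6-oxo-2-(triisopropylsilyloxy)cyclohexa-1,3-dien-1-yl]-3-phenylpropanoate (not isolated) | CC(C)(C)OC(=O)C[C@H](c1ccccc1)C1=C(O[Si](C(C)C)(C(C)C)C(C)C)C=C(OC)CC1=O | intermediate
21 | tert-butyl (R)-3-[2-hydroxy-4-methoxy-6-(triisopropylsilyloxy)phenyl]-3-phenylpropanoate | CC(C)(C)OC(=O)C[C@H](c1ccccc1)c1c(O)cc(OC)cc1O[Si](C(C)C)(C(C)C)C(C)C | intermediate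
22 | tert-butyl (R)-3-[3-formyl-2-hydroxy-4-methoxy-6-(triisopropylsilyloxy)phenyl]-3-phenylpropanoate | CC(C)(C)OC(=O)C[C@H](c1ccccc1)c1c(O)c(C=O)c(OC)cc1O[Si](C(C)C)(C(C)C)C(C)C | intermediate
23 | 4-ethynylanisole | COc1ccc(C#C)cc1 | starting material
24 | tert-butyl (3R)-3-[2-hydroxy-3-[1-hydroxy-3-(4-methoxyphenyl)prop-2-yn-1-yl]-4-methoxy-6-(triisopropylsilyloxy)phenyl]-3-phenylpropanoate, both epimers at the carbinol carbon | CC(C)(C)OC(=O)C[C@H](c1ccccc1)c1c(O)c(C(O)C#Cc2ccc(OC)cc2)c(OC)cc1O[Si](C(C)C)(C(C)C)C(C)C | intermediate
25 | tert-butyl (R)-3-[2-hydroxy-4-methoxy-3-[3-(4-methoxyphenyl)prop-2-ynoyl]-6-(triisopropylsilyloxy)phenyl]-3-phenylpropanoate | CC(C)(C)OC(=O)C[C@H](c1ccccc1)c1c(O)c(C(=O)C#Cc2ccc(OC)cc2)c(OC)cc1O[Si](C(C)C)(C(C)C)C(C)C | intermediate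
26 | tert-butyl (3R)-3-[3-[3-(diethylamino)-3-(4-methoxyphenyl)prop-2-enoyl]-2-hydroxy-4-methoxy-6-(triisopropylsilyloxy)phenyl]-3-phenylpropanoate, alkene geometry not defined (not isolated) | CC(C)(C)OC(=O)C[C@H](c1ccccc1)c1c(O)c(C(=O)C=C(N(CC)CC)c2ccc(OC)cc2)c(OC)cc1O[Si](C(C)C)(C(C)C)C(C)C | intermediate
27 | tert-butyl (R)-3-[5-methoxy-2-(4-methoxyphenyl)-4-oxo-7-(triisopropylsilyloxy)-4H-chromen-8-yl]-3-phenylpropanoate | CC(C)(C)OC(=O)C[C@H](c1ccccc1)c1c(O[Si](C(C)C)(C(C)C)C(C)C)cc(OC)c2c(=O)cc(-c3ccc(OC)cc3)oc12 | intermediate
28 | tert-butyl (R)-3-[7-hydroxy-5-methoxy-2-(4-methoxyphenyl)-4-oxo-4H-chromen-8-yl]-3-phenylpropanoate | CC(C)(C)OC(=O)C[C@H](c1ccccc1)c1c(O)cc(OC)c2c(=O)cc(-c3ccc(OC)cc3)oc12 | intermediate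
29 | (10R)-5-hydroxy-2-(4-hydroxyphenyl)-10-phenyl-9,10-dihydro-4H,8H-pyrano[2,3-f]chromene-4,8-dione (not isolated) | O=C1C[C@H](c2ccccc2)c3c(O1)cc(O)c4c(=O)cc(-c5ccc(O)cc5)oc34 | intermediate
30 | (R)-3-[5,7-dihydroxy-2-(4-hydroxyphenyl)-4-oxo-4H-chromen-8-yl]-3-phenylpropanoic acid | O=C(O)C[C@H](c1ccccc1)c1c(O)cc(O)c2c(=O)cc(-c3ccc(O)cc3)oc12 | target

## Step count and least certain steps

Total step count: 14. Longest linear sequence: 12 steps (steps 1 to 5, 8, 9 to 14); steps 6 and 7 form the two-step side branch to 16.

**Step 8 (key step).** Most likely failure: inefficient capture of the photogenerated ketene. It is formed at low stationary concentration and can be consumed by self-condensation, and the accumulating aromatic product screens the 254 nm light so that the Wolff rearrangement stalls. In the thermal phase, silyl migration in the siloxyalkyne or acyl transfer from the ester to the new phenol can erode the material. Fallback: generate the same vinylketene 17 thermally, without light and without a diazo compound, by four-electron electrocyclic opening of 3‑methoxycyclobut-2-en-1-one F1 (the methyl enol ether of cyclobutane-1,3-dione, from O‑methylation of the dione). Heating 12 with F1 in toluene at 80 to 110 °C is the thermal form of the same benzannulation and should pass through 18, 19 and 20. It sets out from 12 and returns at 21.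

**Step 5.** Most likely failure: loss of chemoselectivity in the metalation. Proton transfer from the ester α-methylene to the acetylide, or attack of n-BuLi on the ester, can compete while the mixture warms for the oxygen transfer, leaving the oxidation incomplete. Fallback: oxidise where no ester exists. Acid 8 is converted with two equivalents of n-BuLi into the carboxylate and acetylide dianion, oxidised with LiOOt-Bu and silylated on both oxygens with TIPSOTf to give triisopropylsilyl (R)-3-phenyl-5-(triisopropylsilyloxy)pent-4-ynoate F2. F2 takes the place of 12 in the benzannulation with 16 and should give triisopropylsilyl (R)-3-[2-hydroxy-4-methoxy-6-(triisopropylsilyloxy)phenyl]-3-phenylpropanoate F3. The silyl ester alone is cleaved with K2CO3 in aqueous MeOH at 0 °C to (R)-3-[2-hydroxy-4-methoxy-6-(triisopropylsilyloxy)phenyl]-3-phenylpropanoic acid F4, which is tert-butylated with the trichloroacetimidate as in step 4. It sets out from 8 and returns at 21.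

**Step 2.** Most likely failure: insufficient enantioselection or rate, through competing alkyne oligomerisation at rhodium or hydrolytic cleavage of 3 in the aqueous medium. Fallback: racemic conjugate addition and classical resolution. HC≡CMgBr adds to 3 (THF, −40 → 0 °C) to give racemic 2,2-dimethyl-5-(1-phenylprop-2-yn-1-yl)-1,3-dioxane-4,6-dione F5. Hydrolysis and decarboxylation (DMF/H2O, 100 °C) give racemic 3‑phenylpent-4-ynoic acid F6. Crystallisation with 1-phenylethylamine (of the handedness that forms the less soluble salt with the (S)-acid) gives 1-phenylethylammonium (S)-3-phenylpent-4-ynoate F7, from which dilute acid liberates 8. It sets out from 3 and returns at 8.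

**Step 10.** Most likely failure: sluggish addition. The formyl group is flanked by a methoxy group and a lithium phenoxide whose donation lowers its electrophilicity, so the weakly nucleophilic acetylide adds slowly, and warming brings attack on the ester. Fallback: build C2–C3 by aldol condensation (chalcone route). MeMgBr (or MeTi(Oi-Pr)3) adds to 22 to give tert-butyl (3R)-3-[2-hydroxy-3-(1-hydroxyethyl)-4-methoxy-6-(triisopropylsilyloxy)phenyl]-3-phenylpropanoate F8. MnO2 gives tert-butyl (R)-3-[3-acetyl-2-hydroxy-4-methoxy-6-(triisopropylsilyloxy)phenyl]-3-phenylpropanoate F9. Claisen–Schmidt condensation with 4‑methoxybenzaldehyde (KOH, EtOH, rt), in which the silyl ether is also cleaved, gives tert-butyl (R)-3-[2,6-dihydroxy-4-methoxy-3-[(E)-3-(4-methoxyphenyl)prop-2-enoyl]phenyl]-3-phenylpropanoate F10. I2 (cat.) in DMSO at 120 °C closes and dehydrogenates it to the flavone. It sets out from 22 and returns at 28.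

**Step 14.** Most likely failure: incomplete cleavage of the unactivated ring B methyl ether within the window in which Lewis acid exposure is safe, together with partition of the material between open acid, lactone and boron chelates, which makes the end point hard to drive and to judge. Harsher protic conditions are excluded because they invite opening and reclosure of ring C through the C5 oxygen. Fallback: separate the events. CF3CO2H in CH2Cl2 first removes the tert-butyl group from 28 and closes the lactone deliberately, giving (10R)-5-methoxy-2-(4-methoxyphenyl)-10-phenyl-9,10-dihydro-4H,8H-pyrano[2,3-f]chromene-4,8-dione F11, a single neutral compound that can be purified. Its two methyl ethers are then cleaved (BBr3, or BCl3 with n-Bu4NI) to lactone 29, which is isolated and opened with LiOH as in step 14. It sets out from 28 and returns at 29.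

## Further compounds

F1 | step 8 | 3-methoxycyclobut-2-en-1-one | COC1=CC(=O)C1
F2 | step 5 | triisopropylsilyl (R)-3-phenyl-5-(triisopropylsilyloxy)pent-4-ynoate | CC(C)[Si](C(C)C)(C(C)C)OC(=O)C[C@H](c1ccccc1)C#CO[Si](C(C)C)(C(C)C)C(C)C
F3 | step 5 | triisopropylsilyl (R)-3-[2-hydroxy-4-methoxy-6-(triisopropylsilyloxy)phenyl]-3-phenylpropanoate | CC(C)[Si](C(C)C)(C(C)C)OC(=O)C[C@H](c1ccccc1)c1c(O)cc(OC)cc1O[Si](C(C)C)(C(C)C)C(C)C
F4 | step 5 | (R)-3-[2-hydroxy-4-methoxy-6-(triisopropylsilyloxy)phenyl]-3-phenylpropanoic acid | OC(=O)C[C@H](c1ccccc1)c1c(O)cc(OC)cc1O[Si](C(C)C)(C(C)C)C(C)C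
F5 | step 2 | racemic 2,2-dimethyl-5-(1-phenylprop-2-yn-1-yl)-1,3-dioxane-4,6-dione | CC1(C)OC(=O)C(C(C#C)c2ccccc2)C(=O)O1
F6 | step 2 | racemic 3-phenylpent-4-ynoic acid | OC(=O)CC(C#C)c1ccccc1
F7 | step 2 | 1-phenylethylammonium (S)-3-phenylpent-4-ynoate (one enantiomer of the amine, its stereochemistry not shown) | [O-]C(=O)C[C@H](c1ccccc1)C#C.CC([NH3+])c1ccccc1
F8 | step 10 | tert-butyl (3R)-3-[2-hydroxy-3-(1-hydroxyethyl)-4-methoxy-6-(triisopropylsilyloxy)phenyl]-3-phenylpropanoate, both epimers at the carbinol carbon | CC(C)(C)OC(=O)C[C@H](c1ccccc1)c1c(O)c(C(C)O)c(OC)cc1O[Si](C(C)C)(C(C)C)C(C)C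
F9 | step 10 | tert-butyl (R)-3-[3-acetyl-2-hydroxy-4-methoxy-6-(triisopropylsilyloxy)phenyl]-3-phenylpropanoate | CC(C)(C)OC(=O)C[C@H](c1ccccc1)c1c(O)c(C(C)=O)c(OC)cc1O[Si](C(C)C)(C(C)C)C(C)C
F10 | step 10 | tert-butyl (R)-3-[2,6-dihydroxy-4-methoxy-3-[(E)-3-(4-methoxyphenyl)prop-2-enoyl]phenyl]-3-phenylpropanoate | CC(C)(C)OC(=O)C[C@H](c1ccccc1)c1c(O)c(C(=O)/C=C/c2ccc(OC)cc2)c(OC)cc1O
F11 | step 14 | (10R)-5-methoxy-2-(4-methoxyphenyl)-10-phenyl-9,10-dihydro-4H,8H-pyrano[2,3-f]chromene-4,8-dione | O=C1C[C@H](c2ccccc2)c3c(O1)cc(OC)c4c(=O)cc(-c5ccc(OC)cc5)oc34
A1 | alternative 1 | 2-[4-(methoxymethoxy)phenyl]-5-(4-methylphenylsulfinyl)-4H-pyran-4-one | COCOc1ccc(cc1)-c1cc(=O)c(S(=O)c2ccc(C)cc2)co1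
A2 | alternative 1 | tert-butyl (3S)-7-methoxy-3-phenyl-5,7-bis(trimethylsilyloxy)hepta-4,6-dienoate | CC(C)(C)OC(=O)C[C@H](c1ccccc1)C=C(O[Si](C)(C)C)C=C(OC)O[Si](C)(C)C
A3 | alternative 1 | tert-butyl (R)-3-[5,7-dihydroxy-2-(4-(methoxymethoxy)phenyl)-4-oxochromen-8-yl]-3-phenylpropanoate | CC(C)(C)OC(=O)C[C@H](c1ccccc1)c1c(O)cc(O)c2c(=O)cc(-c3ccc(OCOC)cc3)oc12
A4 | alternative 2 | methyl (R)-3-[2,4-dimethoxy-6-(trifluoromethylsulfonyloxy)-5-(trimethylsilyl)phenyl]-3-phenylpropanoate | COC(=O)C[C@H](c1ccccc1)c1c(OC)cc(OC)c([Si](C)(C)C)c1OS(=O)(=O)C(F)(F)F
A5 | alternative 2 | 3-(4-methoxyphenyl)propiolic acid | COc1ccc(C#CC(=O)O)cc1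
A6 | alternative 2 | methyl (R)-3-[5,7-dimethoxy-2-(4-methoxyphenyl)-4-oxochromen-8-yl]-3-phenylpropanoate | COC(=O)C[C@H](c1ccccc1)c1c(OC)cc(OC)c2c(=O)cc(-c3ccc(OC)cc3)oc12
A7 | alternative 3 | methyl (R)-3-[2-(benzyloxy)-4,6-dimethoxyphenyl]pent-4-ynoate | COC(=O)C[C@H](C#C)c1c(OCc2ccccc2)cc(OC)cc1OC
A8 | alternative 3 | buta-1,3-diene | C=CC=C
A9 | alternative 3 | methyl (R)-3-[2-(benzyloxy)-4,6-dimethoxyphenyl]-3-phenylpropanoate | COC(=O)C[C@H](c1ccccc1)c1c(OCc2ccccc2)cc(OC)cc1OC
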